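## Structural features

Theaflavin-3-gallate is built on a benzotropolone (5H-benzo[7]annulen-5-one, numbered C1 to C9a). A benzo ring with free hydroxyls on C3 and C4 is fused through C4a and C9a to a seven-membered ring that holds the C5 ketone and the C6 hydroxyl. Two 5,7-dihydroxyflavan-3-ol units are attached through their C2 atoms: flavan G on C1 of the benzo ring and flavan F on C8 of the seven-membered ring. In each flavan the stereocentres C2 and C3 are neighbours and cis (2R,3R, the epicatechin arrangement); the two pairs are remote and cannot steer each other. The C3 hydroxyl of flavan G is a gallate ester while that of flavan F is free, so two nearly identical secondary alcohols must be told apart. Fragile features are the nine phenolic and tropolone hydroxyls (air oxidation, chelation), the gallate ester (base), the tropolone ring (nucleophiles, over-reduction) and the benzylic C2–O1 bonds, through which the cis flavans can epimerise to the trans series. The real difficulty is the core: a pentasubstituted benzo ring with the contiguous pattern C1(carbon)–C9a–C4a–C4(O)–C3(O), and a seven-membered ring that must reach tropolone oxidation level with a carbon substituent on C8. The key step exploits the fact that C7=C8 joins two carbons outside the arene while C5 and C6 carry the oxygens of a vinylglycolyl ketone: a C5(=O)–C6(O)–C7=CH2 arm on C4a and a C9H2–C8(=CH2) arm on C9a close at C7=C8 to a 6-oxy-6,9-dihydro-5-one, one oxidation at C6 away from the tropolone.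

## Logic of the disconnections

33 to 32: the eleven O–benzyl bonds are cut. Every phenol, the tropolone hydroxyl and the flavan F alcohol then wear the same group, and the air-sensitive polyphenol appears only in the last step. The forward hydrogenolysis must spare the ester, the C2–O1 bonds and the tropolone ring.

32 to 30 and 31: the ester C–O bond on C3 of flavan G is cut. This removes eleven heavy-atom-rich substituents as a commercial acid. It demands that 30 has only one free hydroxyl, so the flavan F alcohol must already be capped.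

30 back to 25 (through 29, 28 with 22, 27 and 26): ring C of flavan G is opened at C4–C4a (arene onto a terminal epoxide), then at O1–C2 (aryl ether made with inversion), then the epoxide oxygen and the vinyl–carbinol bond are removed, and the formyl group on C1 is traced to the bromide. Ring A arrives as commercial 22 and both stereocentres come from one tartrate-controlled epoxidation. The forward sequence needs the erythro epoxy alcohol followed by clean inversion to give the cis flavan, and the reagent must override the remote stereocentres of flavan F.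

25 back to 19 (through 24, 23, 21 with 22, and 20): the same cuts are applied to flavan F. Flavan F is built first because its aldehyde handle on C8 is uncovered together with the tropolone, whereas the C1 bromide is inert and needs no protection. The cost is one benzyl cap (24 to 25).

19 back to 15 (through 18, 17 and 16): no skeletal bond is cut. The tropolone is read as the enol of a 5,6-dione with C7=C8, and the C8 aldehyde as a silyl-protected carbinol. Both silyl ethers leave in one operation and both alcohols are oxidised in one operation. The forward step relies on the acidity of the C9 hydrogens of 17.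

15 to 14: the C7=C8 bond is cut. It is the only ring bond between two non-arene sp2 carbons, and cutting it leaves two simple arms on adjacent arene carbons. The seven-membered ring problem becomes the synthesis of a pentasubstituted benzene. The forward metathesis must form a trisubstituted ring alkene in preference to intermolecular reaction.

14 to 9 and 12: the C4a–C5 bond is cut (aryl nucleophile plus Weinreb amide). The forward step requires metalation of only the bromide that lies next to the benzyloxy group. 12 comes from 10 through 11.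

9 to 5 and 8: the C9–C8 bond is cut (benzylic sp3–sp2 coupling). Palladium must choose the benzylic bromide over two aryl bromides. 8 comes from 6 through 7.

5 back to 1 (through 4, 3 and 2): the formyl carbon of 1 becomes C9. The free hydroxyl of 1 directs one bromine to its ortho position (the future C4a) and one to its para position (the future C1), and is then benzylated.

## Other disconnections considered

Alternative 1: The cut is the C4–C4a bond of flavan F, made last on a compound that already holds the benzylated benzotropolone, flavan G and its gallate. Forward, AuCl3 with AgOTf would activate the terminal epoxide of the aryl ether A2, and the ortho carbon of its 3,5-bis(benzyloxy)phenoxy group would attack C4 in a 6-endo Friedel–Crafts closure to give A1 with the flavan F hydroxyl free.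
- In its favour: no stereocentre is touched in the closure, ring A comes from a commercial phenol, and the C3 hydroxyl appears unprotected exactly where the target needs it.
- Against it here: it says nothing about how the benzotropolone is made. The C8 handle would have to stay masked through the whole flavan G sequence. The gallate would have to survive a vinyl-metal addition, a titanium-alkoxide epoxidation and a Lewis acid, and the most valuable, most Lewis-basic intermediate would meet the gold catalyst.
- Comparison: on mechanism it is the equal of the chosen plan, which uses the same type of closure for ring C of both flavans (steps 18 and 24) but in the order F before G. On step economy it is slightly the better on paper, since it saves the benzylation of step 19, although late unmasking and oxidation of the C8 carbinol would use up that saving. On structure it addresses a ring that is routine and leaves the seven-membered ring to other chemistry, so it complements the metathesis and does not replace it.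

Alternative 2: The cuts are C6–C7 and C8–C9 of the seven-membered ring, plus a temporary C6–O bond to an oxygen that bridges C6 and C9. Forward, Rh2(OAc)4 would turn the diazoketone A4 into a rhodium carbenoid at C6; the ortho formyl oxygen would add to give a cyclic carbonyl ylide, which would add across the alkyne of the ynone A5 to give the oxygen-bridged adduct A3. Bridge opening would later give the tropolone, and the keto side chain on C8 would be closed to flavan F.
- In its favour: two rings and three bonds form in one step, the C5/C6 oxygen pattern is delivered directly, and the C8 substituent arrives as the whole C2–C3–C4–ring A chain of flavan F with C3 already set. On convergence and on bonds formed per step it is the better.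
- Against it here: the regiochemistry of the dipolar addition (acyl on C8, not C7) rests on orbital bias and not on connectivity. A diazo group must be installed and handled on a late, gallate-bearing compound. The alpha-alkoxy ynone stereocentre can epimerise, and the bridge opening and the cis-selective closure of flavan F remain to be solved with substrate control at C2.
- Comparison: on structure it builds more per step. On mechanism the chosen metathesis is more predictable, because two tethered alkenes cannot give a regioisomer. On step economy the alternative is equal or better after its key step, but both fragments need longer preparation, so the overall count should be comparable.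

Alternative 3: The seven-membered ring is traced to a six-membered one. C8 is inserted as a dibromocarbene carbon, so the bonds C7–C8 and C8–C9 are cut and the C7–C9 bond is broken in the expansion. Forward, base would enolise the acyloin A7 (a dibromocarbene adduct); the enolate would push open the internal cyclopropane bond while bromide leaves C8, and the ring would grow to the 8-bromotropolone A6.
- In its favour: it is short, classical and metal-free, and it gives the tropolone oxidation level without a separate oxidation. On step count to the benzotropolone core it is the better. The two bromides also differ in reactivity (vinylogous acyl bromide on C8, aryl bromide on C1).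
- Against it here: C8 carries a halogen and not a carbon, so each flavan needs an extra carbon–carbon bond formation, and the plan relies on C8–Br reacting before C1–Br. The expansion also runs under strongly basic conditions on an enolisable acyloin.
- Comparison: on structure the chosen plan is the better, because it delivers C8 with its carbon attached and distinguished from C1 by functional-group type. On mechanism both are predictable and equal. On step economy the alternative wins to the core and loses at the C8 elaboration, so the totals should be about equal.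

Key step: step 11

Assumption: benzylation of the tropolone in step 14 is drawn on O6, the oxygen remote from the C4 benzyloxy group; the O5 isomer would behave alike and converge on 33 in step 26.

Assumption: 10 is used as the racemate because its stereocentre (the later C6) is destroyed in step 13.

Remark on the arene: a 5-bromo-2-hydroxy-3-methoxybenzaldehyde core does not map onto the key-step precursor. Its formyl carbon sits on the future C4a, the position between formyl and bromine (the future C9a) is unsubstituted, and its methyl ether would not leave on hydrogenolysis. The arene is therefore derived from 1, whose formyl carbon becomes C9.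

Remark on the precursor: the C8 carbinol is carried as a silyl ether and not as a p-methoxybenzyl ether. One fluoride treatment then frees both hydroxyls, one oxidation gives both the tropolone and the C8 aldehyde, and no quinone oxidant is needed later in the presence of oxidisable flavan rings.

## Route

Step 1
Reactants: 1 4-(benzyloxy)-3-hydroxybenzaldehyde
Product: 2 4-(benzyloxy)-2,6-dibromo-3-hydroxybenzaldehyde
Conditions: Br2 (2.1 equiv), NaOAc, AcOH, rt
Reagents that add atoms: bromine (BrBr)
Why: Electrophilic aromatic bromination; the free phenol activates only its ortho position C2 and its para position C6, which are the carbons that later carry the ketone arm and the flavan G handle. NaOAc buffers the HBr so the benzyl ether should survive.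

Step 2
Reactants: 2 4-(benzyloxy)-2,6-dibromo-3-hydroxybenzaldehyde
Product: 3 3,4-bis(benzyloxy)-2,6-dibromobenzaldehyde
Conditions: BnBr, K2CO3, DMF, 50 °C
Reagents that add atoms: benzyl bromide (BrCc1ccccc1)
Why: Williamson etherification of the phenoxide; all core oxygens then carry a group that leaves in the final hydrogenolysis.

Step 3
Reactants: 3 3,4-bis(benzyloxy)-2,6-dibromobenzaldehyde
Product: 4 [3,4-bis(benzyloxy)-2,6-dibromophenyl]methanol
Conditions: NaBH4, THF/MeOH, 0 °C
Reagents that add atoms: none
Why: Borohydride reduction of the aldehyde; aryl bromides and benzyl ethers are inert.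

Step 4
Reactants: 4 [3,4-bis(benzyloxy)-2,6-dibromophenyl]methanol
Product: 5 1,2-bis(benzyloxy)-3,5-dibromo-4-(bromomethyl)benzene
Conditions: PBr3, CH2Cl2, 0 °C
Reagents that add atoms: phosphorus tribromide (BrP(Br)Br)
Why: The benzylic alcohol is converted into the bromide through its phosphite ester (SN2 by bromide); the low temperature protects the benzyl ethers.

Step 5
Reactants: 6 2-bromoprop-2-en-1-ol
Product: 7 [(2-bromoprop-2-en-1-yl)oxy](tert-butyl)dimethylsilane
Conditions: TBSCl, imidazole, CH2Cl2, rt
Reagents that add atoms: tert-butyldimethylsilyl chloride (CC(C)(C)[Si](C)(C)Cl)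
Why: Standard silylation of a primary alcohol with imidazole as base and nucleophilic catalyst.

Step 6
Reactants: 7 [(2-bromoprop-2-en-1-yl)oxy](tert-butyl)dimethylsilane
Product: 8 tert-butyldimethyl{[2-(4,4,5,5-tetramethyl-1,3,2-dioxaborolan-2-yl)prop-2-en-1-yl]oxy}silane
Conditions: B2pin2, PdCl2(PPh3)2 (3 mol%), PPh3 (6 mol%), KOPh, toluene, 50 °C
Reagents that add atoms: bis(pinacolato)diboron (CC1(C)OB(OC1(C)C)B1OC(C)(C)C(C)(C)O1)
Why: Miyaura borylation of an alkenyl bromide; the weak base KOPh promotes boron-to-palladium transfer without coupling the product with unreacted bromide.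

Step 7
Reactants: 5 1,2-bis(benzyloxy)-3,5-dibromo-4-(bromomethyl)benzene; 8 tert-butyldimethyl{[2-(4,4,5,5-tetramethyl-1,3,2-dioxaborolan-2-yl)prop-2-en-1-yl]oxy}silane
Product: 9 {[2-({3,4-bis(benzyloxy)-2,6-dibromophenyl}methyl)prop-2-en-1-yl]oxy}(tert-butyl)dimethylsilane
Conditions: Pd(PPh3)4 (5 mol%), K2CO3 (2 M aq), THF, 60 °C
Reagents that add atoms: none
Why: Suzuki–Miyaura sp3–sp2 coupling; zerovalent palladium should insert into the benzylic C–Br bond far faster than into the two electron-rich aryl C–Br bonds that are flanked by ortho substituents, so both aryl bromides are kept.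

Step 8
Reactants: 10 methyl 2-hydroxybut-3-enoate (racemic)
Product: 11 methyl 2-{[tert-butyl(dimethyl)silyl]oxy}but-3-enoate (racemic)
Conditions: TBSCl, imidazole, DMF, rt
Reagents that add atoms: tert-butyldimethylsilyl chloride (CC(C)(C)[Si](C)(C)Cl)
Why: Silylation of the secondary alcohol; the silyl ether survives the organomagnesium steps and the metathesis.

Step 9
Reactants: 11 methyl 2-{[tert-butyl(dimethyl)silyl]oxy}but-3-enoate (racemic)
Product: 12 2-{[tert-butyl(dimethyl)silyl]oxy}-N-methoxy-N-methylbut-3-enamide (racemic)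
Conditions: MeNHOMe·HCl, iPrMgCl, THF, −20 °C
Reagents that add atoms: N,O-dimethylhydroxylamine hydrochloride (CNOC.Cl)
Why: Weinreb amide formation from the ester with the magnesium amide made in the flask; the low temperature should leave the acidic allylic alpha-hydrogen untouched.

Step 10
Reactants: 9 {[2-({3,4-bis(benzyloxy)-2,6-dibromophenyl}methyl)prop-2-en-1-yl]oxy}(tert-butyl)dimethylsilane; 12 2-{[tert-butyl(dimethyl)silyl]oxy}-N-methoxy-N-methylbut-3-enamide (racemic)
Product: 14 1-{2,3-bis(benzyloxy)-5-bromo-6-[2-({[tert-butyl(dimethyl)silyl]oxy}methyl)prop-2-en-1-yl]phenyl}-2-{[tert-butyl(dimethyl)silyl]oxy}but-3-en-1-one (racemic), via arylmagnesium chloride 13 (not isolated)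
Conditions: iPrMgCl·LiCl (1.05 equiv), THF, 0 °C to rt; then 12, 0 °C to rt; aq NH4Cl
Reagents that add atoms: none
Why: Bromine–magnesium exchange is expected at the bromide ortho to the benzyloxy group (inductive stabilisation and chelation of the aryl–magnesium bond), while the bromide para to that group stays. The aryl Grignard reagent then acylates on the Weinreb amide, whose chelated tetrahedral adduct prevents over-addition.

Step 11
Reactants: 14 1-{2,3-bis(benzyloxy)-5-bromo-6-[2-({[tert-butyl(dimethyl)silyl]oxy}methyl)prop-2-en-1-yl]phenyl}-2-{[tert-butyl(dimethyl)silyl]oxy}but-3-en-1-one (racemic)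
Product: 15 3,4-bis(benzyloxy)-1-bromo-6-{[tert-butyl(dimethyl)silyl]oxy}-8-({[tert-butyl(dimethyl)silyl]oxy}methyl)-6,9-dihydro-5H-benzo[7]annulen-5-one (racemic)
Conditions: second-generation Grubbs catalyst RuCl2(=CHPh)(H2IMes)(PCy3) (5 mol%), 1,4-benzoquinone (10 mol%), CH2Cl2 (2 mM), 40 °C
Reagents that add atoms: none
Why: The ruthenium benzylidene should first exchange with the monosubstituted vinyl group of 14, the only alkene it can reach easily, to give an alkylidene on C7; this adds across the 1,1-disubstituted C8=CH2 alkene of the neighbouring arm through a ruthenacyclobutane, whose cycloreversion forms C7=C8 and a ruthenium methylidene that carries the chain and leaves as ethylene. The closest known reaction type is ring-closing metathesis of aryl-tethered dienes to benzo-fused cycloheptenones with formation of a trisubstituted ring alkene under NHC-ligated ruthenium catalysis. The one ring closed is the seven-membered carbocycle, formed from a 1,8-diene by joining C7 and C8 with the new double bond inside the ring; the two arms sit on the adjacent arene carbons C4a and C9a, which holds the alkenes near each other. No stereocentre is created: C6 is already present, is racemic, and is erased in step 13. The step needs ring closure to win over intermolecular metathesis and over double-bond migration; high dilution, the ortho arrangement of the arms, the reluctance of the 1,1-disubstituted alkene to homodimerise and the hydride scavenger 1,4-benzoquinone should secure this. The aryl bromide, the benzyl and silyl ethers and the ketone are inert to the catalyst, and loss of ethylene drives the equilibrium.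

Step 12
Reactants: 15 3,4-bis(benzyloxy)-1-bromo-6-{[tert-butyl(dimethyl)silyl]oxy}-8-({[tert-butyl(dimethyl)silyl]oxy}methyl)-6,9-dihydro-5H-benzo[7]annulen-5-one (racemic)
Product: 16 3,4-bis(benzyloxy)-1-bromo-6-hydroxy-8-(hydroxymethyl)-6,9-dihydro-5H-benzo[7]annulen-5-one (racemic)
Conditions: HF·pyridine, THF, 0 °C to rt
Reagents that add atoms: none
Why: Fluoride cleaves both silyl ethers in one operation; the buffered acidic medium avoids base-induced enolisation of the acyloin.

Step 13
Reactants: 16 3,4-bis(benzyloxy)-1-bromo-6-hydroxy-8-(hydroxymethyl)-6,9-dihydro-5H-benzo[7]annulen-5-one (racemic)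
Product: 18 3,4-bis(benzyloxy)-1-bromo-6-hydroxy-5-oxo-5H-benzo[7]annulene-8-carbaldehyde, via 5,6-dione 17 (not isolated)
Conditions: Dess–Martin periodinane (2.5 equiv), CH2Cl2, 0 °C to rt; then Et3N (cat.)
Reagents that add atoms: none
Why: Dess–Martin oxidation turns the acyloin into the 5,6-dione and the allylic alcohol into the enal. The dione 17 should enolise through its doubly activated C9 hydrogens to the aromatic tropolone, which is the thermodynamic sink.

Step 14
Reactants: 18 3,4-bis(benzyloxy)-1-bromo-6-hydroxy-5-oxo-5H-benzo[7]annulene-8-carbaldehyde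
Product: 19 3,4,6-tris(benzyloxy)-1-bromo-5-oxo-5H-benzo[7]annulene-8-carbaldehyde
Conditions: BnBr, K2CO3, DMF, rt
Reagents that add atoms: benzyl bromide (BrCc1ccccc1)
Why: O-Alkylation of the acidic tropolone masks it against the organometallic, Mitsunobu and acylation steps that follow; either oxygen may be benzylated without consequence for the target.

Step 15
Reactants: 19 3,4,6-tris(benzyloxy)-1-bromo-5-oxo-5H-benzo[7]annulene-8-carbaldehyde
Product: 20 3,4,6-tris(benzyloxy)-1-bromo-8-(1-hydroxyprop-2-en-1-yl)-5H-benzo[7]annulen-5-one (racemic)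
Conditions: CH2=CHMgBr (1.1 equiv), THF, −78 °C; aq NH4Cl
Reagents that add atoms: vinylmagnesium bromide (C=C[Mg]Br)
Why: 1,2-Addition of the Grignard reagent to the aldehyde, which at −78 °C is far more electrophilic than the vinylogous ester of the benzyloxytropone or the aryl bromide; the new carbinol is racemic.

Step 16
Reactants: 20 3,4,6-tris(benzyloxy)-1-bromo-8-(1-hydroxyprop-2-en-1-yl)-5H-benzo[7]annulen-5-one (racemic)
Product: 21 3,4,6-tris(benzyloxy)-1-bromo-8-{(S)-hydroxy[(2R)-oxiran-2-yl]methyl}-5H-benzo[7]annulen-5-one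
Conditions: Ti(OiPr)4 (0.2 equiv), L-(+)-diisopropyl tartrate (0.24 equiv), t-BuOOH (0.6 equiv), 4 Å MS, CH2Cl2, −20 °C
Reagents that add atoms: tert-butyl hydroperoxide (CC(C)(C)OO)
Why: Sharpless kinetic resolution: with L-(+)-tartrate the titanium peroxo complex should epoxidise the (R)-carbinol much faster than the (S)-carbinol and deliver oxygen to one alkene face, giving the erythro epoxy alcohol. The carbinol is then named (S) only because the epoxide carbon outranks the aryl group; the unreacted (S)-enantiomer of 20 is separated.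

Step 17
Reactants: 21 3,4,6-tris(benzyloxy)-1-bromo-8-{(S)-hydroxy[(2R)-oxiran-2-yl]methyl}-5H-benzo[7]annulen-5-one; 22 3,5-bis(benzyloxy)phenol
Product: 23 3,4,6-tris(benzyloxy)-8-{(R)-[3,5-bis(benzyloxy)phenoxy][(2R)-oxiran-2-yl]methyl}-1-bromo-5H-benzo[7]annulen-5-one
Conditions: PPh3, DIAD, toluene, 0 °C to rt
Reagents that add atoms: none
Why: Mitsunobu etherification: the phenol displaces the activated carbinol oxygen with SN2 inversion, which sets C2 of flavan F as R. The electron-poor tropone ring disfavours ionisation, and the epoxide is not touched.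

Step 18
Reactants: 23 3,4,6-tris(benzyloxy)-8-{(R)-[3,5-bis(benzyloxy)phenoxy][(2R)-oxiran-2-yl]methyl}-1-bromo-5H-benzo[7]annulen-5-one
Product: 24 3,4,6-tris(benzyloxy)-8-[(2R,3R)-5,7-bis(benzyloxy)-3-hydroxy-3,4-dihydro-2H-1-benzopyran-2-yl]-1-bromo-5H-benzo[7]annulen-5-one
Conditions: AuCl3 (5 mol%), AgOTf (15 mol%), ClCH2CH2Cl, rt
Reagents that add atoms: none
Why: Intramolecular Friedel–Crafts alkylation: cationic trivalent gold activates the epoxide, and the ortho carbon of the phloroglucinol-type ether attacks the terminal carbon (6-endo) to close ring C. C2 and C3 are not involved, so the cis (2R,3R) relationship is carried over; the two ortho positions are equivalent.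

Step 19
Reactants: 24 3,4,6-tris(benzyloxy)-8-[(2R,3R)-5,7-bis(benzyloxy)-3-hydroxy-3,4-dihydro-2H-1-benzopyran-2-yl]-1-bromo-5H-benzo[7]annulen-5-one
Product: 25 3,4,6-tris(benzyloxy)-1-bromo-8-[(2R,3R)-3,5,7-tris(benzyloxy)-3,4-dihydro-2H-1-benzopyran-2-yl]-5H-benzo[7]annulen-5-one
Conditions: NaH, BnBr, Bu4NI (cat.), DMF, 0 °C to rt
Reagents that add atoms: benzyl bromide (BrCc1ccccc1)
Why: Williamson benzylation of the secondary alkoxide caps the flavan F hydroxyl with a group that leaves in the final hydrogenolysis, so that only flavan G can be acylated later.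

Step 20
Reactants: 25 3,4,6-tris(benzyloxy)-1-bromo-8-[(2R,3R)-3,5,7-tris(benzyloxy)-3,4-dihydro-2H-1-benzopyran-2-yl]-5H-benzo[7]annulen-5-one
Product: 26 3,4,6-tris(benzyloxy)-5-oxo-8-[(2R,3R)-3,5,7-tris(benzyloxy)-3,4-dihydro-2H-1-benzopyran-2-yl]-5H-benzo[7]annulene-1-carbaldehyde
Conditions: Pd(OAc)2 (3 mol%), BuPAd2 (9 mol%), TMEDA, CO/H2 (1:1, 5 bar), toluene, 100 °C
Reagents that add atoms: carbon monoxide ([C-]#[O+])
Why: Palladium-catalysed reductive carbonylation of the aryl bromide (oxidative addition to zerovalent palladium, CO insertion, hydrogenolysis of the acyl–palladium bond); the homogeneous catalyst should not cleave benzyl ethers.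

Step 21
Reactants: 26 3,4,6-tris(benzyloxy)-5-oxo-8-[(2R,3R)-3,5,7-tris(benzyloxy)-3,4-dihydro-2H-1-benzopyran-2-yl]-5H-benzo[7]annulene-1-carbaldehyde
Product: 27 3,4,6-tris(benzyloxy)-1-(1-hydroxyprop-2-en-1-yl)-8-[(2R,3R)-3,5,7-tris(benzyloxy)-3,4-dihydro-2H-1-benzopyran-2-yl]-5H-benzo[7]annulen-5-one (both carbinol epimers)
Conditions: CH2=CHMgBr (1.1 equiv), THF, −78 °C; aq NH4Cl
Reagents that add atoms: vinylmagnesium bromide (C=C[Mg]Br)
Why: Chemoselective 1,2-addition to the aldehyde as in step 15; the remote flavan F exerts no control, so both carbinol epimers should form.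

Step 22
Reactants: 27 3,4,6-tris(benzyloxy)-1-(1-hydroxyprop-2-en-1-yl)-8-[(2R,3R)-3,5,7-tris(benzyloxy)-3,4-dihydro-2H-1-benzopyran-2-yl]-5H-benzo[7]annulen-5-one (both carbinol epimers)
Product: 28 3,4,6-tris(benzyloxy)-1-{(S)-hydroxy[(2R)-oxiran-2-yl]methyl}-8-[(2R,3R)-3,5,7-tris(benzyloxy)-3,4-dihydro-2H-1-benzopyran-2-yl]-5H-benzo[7]annulen-5-one
Conditions: Ti(OiPr)4 (0.2 equiv), L-(+)-diisopropyl tartrate (0.24 equiv), t-BuOOH (0.6 equiv), 4 Å MS, CH2Cl2, −20 °C
Reagents that add atoms: tert-butyl hydroperoxide (CC(C)(C)OO)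
Why: Reagent-controlled Sharpless epoxidation as in step 16: only the (R)-carbinol epimer should be epoxidised, to the erythro epoxy alcohol; the (S)-epimer stays as the alkene and is removed.

Step 23
Reactants: 28 3,4,6-tris(benzyloxy)-1-{(S)-hydroxy[(2R)-oxiran-2-yl]methyl}-8-[(2R,3R)-3,5,7-tris(benzyloxy)-3,4-dihydro-2H-1-benzopyran-2-yl]-5H-benzo[7]annulen-5-one; 22 3,5-bis(benzyloxy)phenol
Product: 29 3,4,6-tris(benzyloxy)-1-{(R)-[3,5-bis(benzyloxy)phenoxy][(2R)-oxiran-2-yl]methyl}-8-[(2R,3R)-3,5,7-tris(benzyloxy)-3,4-dihydro-2H-1-benzopyran-2-yl]-5H-benzo[7]annulen-5-one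
Conditions: PPh3, DIAD, toluene, 0 °C to rt
Reagents that add atoms: none
Why: Mitsunobu etherification with SN2 inversion sets C2 of flavan G as R; no other free hydroxyl is present.

Step 24
Reactants: 29 3,4,6-tris(benzyloxy)-1-{(R)-[3,5-bis(benzyloxy)phenoxy][(2R)-oxiran-2-yl]methyl}-8-[(2R,3R)-3,5,7-tris(benzyloxy)-3,4-dihydro-2H-1-benzopyran-2-yl]-5H-benzo[7]annulen-5-one
Product: 30 3,4,6-tris(benzyloxy)-1-[(2R,3R)-5,7-bis(benzyloxy)-3-hydroxy-3,4-dihydro-2H-1-benzopyran-2-yl]-8-[(2R,3R)-3,5,7-tris(benzyloxy)-3,4-dihydro-2H-1-benzopyran-2-yl]-5H-benzo[7]annulen-5-one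
Conditions: AuCl3 (5 mol%), AgOTf (15 mol%), ClCH2CH2Cl (5 mM), rt
Reagents that add atoms: none
Why: Gold-catalysed 6-endo epoxide–arene cyclisation as in step 18 closes ring C of flavan G and frees its C3 hydroxyl with C2 and C3 untouched. High dilution should keep the electron-rich ring A of flavan F from intercepting the epoxide intermolecularly.

Step 25
Reactants: 30 3,4,6-tris(benzyloxy)-1-[(2R,3R)-5,7-bis(benzyloxy)-3-hydroxy-3,4-dihydro-2H-1-benzopyran-2-yl]-8-[(2R,3R)-3,5,7-tris(benzyloxy)-3,4-dihydro-2H-1-benzopyran-2-yl]-5H-benzo[7]annulen-5-one; 31 3,4,5-tris(benzyloxy)benzoic acid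
Product: 32 (2R,3R)-5,7-bis(benzyloxy)-2-{3,4,6-tris(benzyloxy)-5-oxo-8-[(2R,3R)-3,5,7-tris(benzyloxy)-3,4-dihydro-2H-1-benzopyran-2-yl]-5H-benzo[7]annulen-1-yl}-3,4-dihydro-2H-1-benzopyran-3-yl 3,4,5-tris(benzyloxy)benzoate
Conditions: DCC, DMAP, CH2Cl2, rt
Reagents that add atoms: none
Why: Steglich esterification; 30 has a single free hydroxyl, so the galloyl group can only enter at C3 of flavan G, and the mild conditions leave C2 alone.

Step 26
Reactants: 32 (2R,3R)-5,7-bis(benzyloxy)-2-{3,4,6-tris(benzyloxy)-5-oxo-8-[(2R,3R)-3,5,7-tris(benzyloxy)-3,4-dihydro-2H-1-benzopyran-2-yl]-5H-benzo[7]annulen-1-yl}-3,4-dihydro-2H-1-benzopyran-3-yl 3,4,5-tris(benzyloxy)benzoate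
Product: 33 theaflavin-3-gallate
Conditions: H2 (1 atm), Pd(OH)2/C, THF/MeOH, rt
Reagents that add atoms: none
Why: Hydrogenolysis of all eleven benzyl ethers in one operation. The ester and the flavan C2–O bonds should be retained, and the aromatic tropolone ring is expected to be reduced much more slowly than the O–benzyl bonds are cleaved.

## Compound list

1 | 4-(benzyloxy)-3-hydroxybenzaldehyde | O=Cc1ccc(OCc2ccccc2)c(O)c1 | starting material
2 | 4-(benzyloxy)-2,6-dibromo-3-hydroxybenzaldehyde | O=Cc1c(Br)cc(OCc2ccccc2)c(O)c1Br | intermediate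
3 | 3,4-bis(benzyloxy)-2,6-dibromobenzaldehyde | O=Cc1c(Br)cc(OCc2ccccc2)c(OCc2ccccc2)c1Br | intermediate
4 | [3,4-bis(benzyloxy)-2,6-dibromophenyl]methanol | OCc1c(Br)cc(OCc2ccccc2)c(OCc2ccccc2)c1Br | intermediate
5 | 1,2-bis(benzyloxy)-3,5-dibromo-4-(bromomethyl)benzene | BrCc1c(Br)cc(OCc2ccccc2)c(OCc2ccccc2)c1Br | intermediate
6 | 2-bromoprop-2-en-1-ol | C=C(Br)CO | starting material
7 | [(2-bromoprop-2-en-1-yl)oxy](tert-butyl)dimethylsilane | C=C(Br)CO[Si](C)(C)C(C)(C)C | intermediate
8 | tert-butyldimethyl{[2-(4,4,5,5-tetramethyl-1,3,2-dioxaborolan-2-yl)prop-2-en-1-yl]oxy}silane | C=C(CO[Si](C)(C)C(C)(C)C)B1OC(C)(C)C(C)(C)O1 | intermediate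
9 | {[2-({3,4-bis(benzyloxy)-2,6-dibromophenyl}methyl)prop-2-en-1-yl]oxy}(tert-butyl)dimethylsilane | C=C(CO[Si](C)(C)C(C)(C)C)Cc1c(Br)cc(OCc2ccccc2)c(OCc2ccccc2)c1Br | intermediate
10 | methyl 2-hydroxybut-3-enoate (racemic) | C=CC(O)C(=O)OC | starting material
11 | methyl 2-{[tert-butyl(dimethyl)silyl]oxy}but-3-enoate (racemic) | C=CC(O[Si](C)(C)C(C)(C)C)C(=O)OC | intermediate
12 | 2-{[tert-butyl(dimethyl)silyl]oxy}-N-methoxy-N-methylbut-3-enamide (racemic) | C=CC(O[Si](C)(C)C(C)(C)C)C(=O)N(C)OC | intermediate
13 | {2,3-bis(benzyloxy)-5-bromo-6-[2-({[tert-butyl(dimethyl)silyl]oxy}methyl)prop-2-en-1-yl]phenyl}magnesium chloride (not isolated) | C=C(CO[Si](C)(C)C(C)(C)C)Cc1c(Br)cc(OCc2ccccc2)c(OCc2ccccc2)c1[Mg]Cl | intermediate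
14 | 1-{2,3-bis(benzyloxy)-5-bromo-6-[2-({[tert-butyl(dimethyl)silyl]oxy}methyl)prop-2-en-1-yl]phenyl}-2-{[tert-butyl(dimethyl)silyl]oxy}but-3-en-1-one (racemic) | C=CC(O[Si](C)(C)C(C)(C)C)C(=O)c1c(CC(=C)CO[Si](C)(C)C(C)(C)C)c(Br)cc(OCc2ccccc2)c1OCc1ccccc1 | intermediate
15 | 3,4-bis(benzyloxy)-1-bromo-6-{[tert-butyl(dimethyl)silyl]oxy}-8-({[tert-butyl(dimethyl)silyl]oxy}methyl)-6,9-dihydro-5H-benzo[7]annulen-5-one (racemic) | O=C1C(O[Si](C)(C)C(C)(C)C)C=C(CO[Si](C)(C)C(C)(C)C)Cc2c(Br)cc(OCc3ccccc3)c(OCc3ccccc3)c12 | intermediate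
16 | 3,4-bis(benzyloxy)-1-bromo-6-hydroxy-8-(hydroxymethyl)-6,9-dihydro-5H-benzo[7]annulen-5-one (racemic) | O=C1C(O)C=C(CO)Cc2c(Br)cc(OCc3ccccc3)c(OCc3ccccc3)c12 | intermediate
17 | 3,4-bis(benzyloxy)-1-bromo-5,6-dioxo-6,9-dihydro-5H-benzo[7]annulene-8-carbaldehyde (not isolated) | O=C1C(=O)C=C(C=O)Cc2c(Br)cc(OCc3ccccc3)c(OCc3ccccc3)c12 | intermediate
18 | 3,4-bis(benzyloxy)-1-bromo-6-hydroxy-5-oxo-5H-benzo[7]annulene-8-carbaldehyde | Brc1cc(OCc2ccccc2)c(OCc2ccccc2)c2c(=O)c(O)cc(C=O)cc12 | intermediate
19 | 3,4,6-tris(benzyloxy)-1-bromo-5-oxo-5H-benzo[7]annulene-8-carbaldehyde | Brc1cc(OCc2ccccc2)c(OCc2ccccc2)c2c(=O)c(OCc3ccccc3)cc(C=O)cc12 | intermediate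
20 | 3,4,6-tris(benzyloxy)-1-bromo-8-(1-hydroxyprop-2-en-1-yl)-5H-benzo[7]annulen-5-one (racemic) | Brc1cc(OCc2ccccc2)c(OCc2ccccc2)c2c(=O)c(OCc3ccccc3)cc(C(O)C=C)cc12 | intermediate
21 | 3,4,6-tris(benzyloxy)-1-bromo-8-{(S)-hydroxy[(2R)-oxiran-2-yl]methyl}-5H-benzo[7]annulen-5-one | Brc1cc(OCc2ccccc2)c(OCc2ccccc2)c2c(=O)c(OCc3ccccc3)cc([C@H](O)[C@H]3CO3)cc12 | intermediate
22 | 3,5-bis(benzyloxy)phenol | Oc1cc(OCc2ccccc2)cc(OCc2ccccc2)c1 | starting material
23 | 3,4,6-tris(benzyloxy)-8-{(R)-[3,5-bis(benzyloxy)phenoxy][(2R)-oxiran-2-yl]methyl}-1-bromo-5H-benzo[7]annulen-5-one | Brc1cc(OCc2ccccc2)c(OCc2ccccc2)c2c(=O)c(OCc3ccccc3)cc([C@@H](Oc3cc(OCc4ccccc4)cc(OCc4ccccc4)c3)[C@H]3CO3)cc12 | intermediate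
24 | 3,4,6-tris(benzyloxy)-8-[(2R,3R)-5,7-bis(benzyloxy)-3-hydroxy-3,4-dihydro-2H-1-benzopyran-2-yl]-1-bromo-5H-benzo[7]annulen-5-one | Brc1cc(OCc2ccccc2)c(OCc2ccccc2)c2c(=O)c(OCc3ccccc3)cc([C@H]3Oc4cc(OCc5ccccc5)cc(OCc5ccccc5)c4C[C@H]3O)cc12 | intermediate
25 | 3,4,6-tris(benzyloxy)-1-bromo-8-[(2R,3R)-3,5,7-tris(benzyloxy)-3,4-dihydro-2H-1-benzopyran-2-yl]-5H-benzo[7]annulen-5-one | Brc1cc(OCc2ccccc2)c(OCc2ccccc2)c2c(=O)c(OCc3ccccc3)cc([C@H]3Oc4cc(OCc5ccccc5)cc(OCc5ccccc5)c4C[C@H]3OCc3ccccc3)cc12 | intermediate
26 | 3,4,6-tris(benzyloxy)-5-oxo-8-[(2R,3R)-3,5,7-tris(benzyloxy)-3,4-dihydro-2H-1-benzopyran-2-yl]-5H-benzo[7]annulene-1-carbaldehyde | O=Cc1cc(OCc2ccccc2)c(OCc2ccccc2)c2c(=O)c(OCc3ccccc3)cc([C@H]3Oc4cc(OCc5ccccc5)cc(OCc5ccccc5)c4C[C@H]3OCc3ccccc3)cc12 | intermediate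
27 | 3,4,6-tris(benzyloxy)-1-(1-hydroxyprop-2-en-1-yl)-8-[(2R,3R)-3,5,7-tris(benzyloxy)-3,4-dihydro-2H-1-benzopyran-2-yl]-5H-benzo[7]annulen-5-one (both carbinol epimers) | C=CC(O)c1cc(OCc2ccccc2)c(OCc2ccccc2)c2c(=O)c(OCc3ccccc3)cc([C@H]3Oc4cc(OCc5ccccc5)cc(OCc5ccccc5)c4C[C@H]3OCc3ccccc3)cc12 | intermediate
28 | 3,4,6-tris(benzyloxy)-1-{(S)-hydroxy[(2R)-oxiran-2-yl]methyl}-8-[(2R,3R)-3,5,7-tris(benzyloxy)-3,4-dihydro-2H-1-benzopyran-2-yl]-5H-benzo[7]annulen-5-one | O[C@H]([C@H]1CO1)c1cc(OCc2ccccc2)c(OCc2ccccc2)c2c(=O)c(OCc3ccccc3)cc([C@H]3Oc4cc(OCc5ccccc5)cc(OCc5ccccc5)c4C[C@H]3OCc3ccccc3)cc12 | intermediate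
29 | 3,4,6-tris(benzyloxy)-1-{(R)-[3,5-bis(benzyloxy)phenoxy][(2R)-oxiran-2-yl]methyl}-8-[(2R,3R)-3,5,7-tris(benzyloxy)-3,4-dihydro-2H-1-benzopyran-2-yl]-5H-benzo[7]annulen-5-one | c1c(OCc2ccccc2)cc(OCc2ccccc2)cc1O[C@@H]([C@H]1CO1)c1cc(OCc2ccccc2)c(OCc2ccccc2)c2c(=O)c(OCc3ccccc3)cc([C@H]3Oc4cc(OCc5ccccc5)cc(OCc5ccccc5)c4C[C@H]3OCc3ccccc3)cc12 | intermediate
30 | 3,4,6-tris(benzyloxy)-1-[(2R,3R)-5,7-bis(benzyloxy)-3-hydroxy-3,4-dihydro-2H-1-benzopyran-2-yl]-8-[(2R,3R)-3,5,7-tris(benzyloxy)-3,4-dihydro-2H-1-benzopyran-2-yl]-5H-benzo[7]annulen-5-one | O[C@@H]1Cc2c(OCc3ccccc3)cc(OCc3ccccc3)cc2O[C@@H]1c1cc(OCc2ccccc2)c(OCc2ccccc2)c2c(=O)c(OCc3ccccc3)cc([C@H]3Oc4cc(OCc5ccccc5)cc(OCc5ccccc5)c4C[C@H]3OCc3ccccc3)cc12 | intermediate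
31 | 3,4,5-tris(benzyloxy)benzoic acid | OC(=O)c1cc(OCc2ccccc2)c(OCc2ccccc2)c(OCc2ccccc2)c1 | starting material
32 | (2R,3R)-5,7-bis(benzyloxy)-2-{3,4,6-tris(benzyloxy)-5-oxo-8-[(2R,3R)-3,5,7-tris(benzyloxy)-3,4-dihydro-2H-1-benzopyran-2-yl]-5H-benzo[7]annulen-1-yl}-3,4-dihydro-2H-1-benzopyran-3-yl 3,4,5-tris(benzyloxy)benzoate | O=C(O[C@@H]1Cc2c(OCc3ccccc3)cc(OCc3ccccc3)cc2O[C@@H]1c1cc(OCc2ccccc2)c(OCc2ccccc2)c2c(=O)c(OCc3ccccc3)cc([C@H]3Oc4cc(OCc5ccccc5)cc(OCc5ccccc5)c4C[C@H]3OCc3ccccc3)cc12)c1cc(OCc2ccccc2)c(OCc2ccccc2)c(OCc2ccccc2)c1 | intermediate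
33 | theaflavin-3-gallate | O=C(O[C@@H]1Cc2c(O)cc(O)cc2O[C@@H]1c1cc(O)c(O)c2c(=O)c(O)cc([C@H]3Oc4cc(O)cc(O)c4C[C@H]3O)cc12)c1cc(O)c(O)c(O)c1 | target

## Step count and least certain steps

Total step count: 26. Longest linear sequence: 22 steps (steps 1 to 4, 7, 10 and 11 to 26).

Step 11 (key step). What may go wrong: slow or incomplete ring closure. The alkylidene formed at the vinyl group can be held in a chelate by the neighbouring C5 carbonyl and the silyl ether oxygen, and the 1,1-disubstituted partner is hindered. Long heating would then allow double-bond migration by ruthenium hydrides or intermolecular metathesis. Fallback: setting out from 14, reduction of the ketone (NaBH4, CeCl3·7H2O, MeOH, −40 °C) gives the carbinol 1-{2,3-bis(benzyloxy)-5-bromo-6-[2-({[tert-butyl(dimethyl)silyl]oxy}methyl)prop-2-en-1-yl]phenyl}-2-{[tert-butyl(dimethyl)silyl]oxy}but-3-en-1-ol F1 as a diastereomer mixture, in which the chelating carbonyl is gone. Ring-closing metathesis of this diene carbinol with the same ruthenium catalyst should give the cycloheptenol 3,4-bis(benzyloxy)-1-bromo-6-{[tert-butyl(dimethyl)silyl]oxy}-8-({[tert-butyl(dimethyl)silyl]oxy}methyl)-6,9-dihydro-5H-benzo[7]annulen-5-ol F2. Dess–Martin oxidation of its C5 carbinol brings the route back at 15.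

Step 10. What may go wrong: loss of the aryl Grignard reagent by proton transfer, because the doubly ortho-substituted 13 is hindered and 12 has an acidic allylic alpha-hydrogen. A lesser worry is partial exchange at the second bromide. Fallback: setting out from 11 and 9, reduction of 11 with iBu2AlH (CH2Cl2, −78 °C) gives the aldehyde 2-{[tert-butyl(dimethyl)silyl]oxy}but-3-enal F3. This much more electrophilic partner should capture 13 (made from 9 as before) at −40 °C to give the carbinol F1 described above. Dess–Martin oxidation of F1 returns the route at 14.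

Step 16 (the same reaction recurs in step 22). What may go wrong: slow epoxidation of the hindered vinyl carbinol, so that the rate difference between the enantiomers erodes, and titanium-mediated opening of the sensitive epoxy alcohol. The resolution also discards half of the material by design. Fallback: setting out from 19, catalytic enantioselective vinyl transfer (Zn(CH=CH2)2, a chiral beta-amino alcohol ligand in the enantiomeric form that gives the (R)-carbinol, toluene, 0 °C) should give the single enantiomer 3,4,6-tris(benzyloxy)-1-bromo-8-[(1R)-1-hydroxyprop-2-en-1-yl]-5H-benzo[7]annulen-5-one F4. Its matched epoxidation with the same Ti(OiPr)4/L-(+)-tartrate reagent, now run to full conversion, rejoins the route at 21.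

Step 18 (the same reaction recurs in step 24). What may go wrong: sequestration of the Lewis acid by the basic tropone carbonyl and the many ether oxygens, so that epoxide activation is slow; under forcing conditions the epoxide may rearrange to a carbonyl compound or open at its internal carbon. Fallback: the arene is activated instead of the epoxide. Setting out from 21, Mitsunobu etherification with an excess of 5-(benzyloxy)benzene-1,3-diol gives 3,4,6-tris(benzyloxy)-8-{(R)-[3-(benzyloxy)-5-hydroxyphenoxy][(2R)-oxiran-2-yl]methyl}-1-bromo-5H-benzo[7]annulen-5-one F5. With K2CO3 in 2,2,2-trifluoroethanol at 50 °C, the phenolate, whose oxygen cannot reach the epoxide, should attack the terminal carbon through a ring carbon ortho to the ether oxygen (anionic aryl participation, no Lewis acid) to give 3,4,6-tris(benzyloxy)-8-[(2R,3R)-7-(benzyloxy)-3,5-dihydroxy-3,4-dihydro-2H-1-benzopyran-2-yl]-1-bromo-5H-benzo[7]annulen-5-one F6. Closure at the other ortho carbon would give the regioisomeric phenol, which converges in the next operation. Double benzylation (NaH, BnBr, DMF) of the phenol and the C3 alcohol returns the route at 25.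

Step 26. What may go wrong: partial saturation of the seven-membered tropolone ring, or incomplete cleavage of the hindered secondary benzyl ether on flavan F, during the long exposure needed to remove eleven benzyl groups. Fallback: setting out from 32, Lewis-acid debenzylation with BCl3 and pentamethylbenzene as cation scavenger (CH2Cl2, −78 °C) removes the benzyl groups without hydrogen and arrives directly at 33.

## Further compounds

F1 | step 11 | 1-{2,3-bis(benzyloxy)-5-bromo-6-[2-({[tert-butyl(dimethyl)silyl]oxy}methyl)prop-2-en-1-yl]phenyl}-2-{[tert-butyl(dimethyl)silyl]oxy}but-3-en-1-ol (diastereomer mixture) | C=CC(O[Si](C)(C)C(C)(C)C)C(O)c1c(CC(=C)CO[Si](C)(C)C(C)(C)C)c(Br)cc(OCc2ccccc2)c1OCc1ccccc1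
F2 | step 11 | 3,4-bis(benzyloxy)-1-bromo-6-{[tert-butyl(dimethyl)silyl]oxy}-8-({[tert-butyl(dimethyl)silyl]oxy}methyl)-6,9-dihydro-5H-benzo[7]annulen-5-ol (diastereomer mixture) | OC1C(O[Si](C)(C)C(C)(C)C)C=C(CO[Si](C)(C)C(C)(C)C)Cc2c(Br)cc(OCc3ccccc3)c(OCc3ccccc3)c12
F3 | step 10 | 2-{[tert-butyl(dimethyl)silyl]oxy}but-3-enal (racemic) | C=CC(O[Si](C)(C)C(C)(C)C)C=O
F4 | step 16 | 3,4,6-tris(benzyloxy)-1-bromo-8-[(1R)-1-hydroxyprop-2-en-1-yl]-5H-benzo[7]annulen-5-one | Brc1cc(OCc2ccccc2)c(OCc2ccccc2)c2c(=O)c(OCc3ccccc3)cc([C@H](O)C=C)cc12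
F5 | step 18 | 3,4,6-tris(benzyloxy)-8-{(R)-[3-(benzyloxy)-5-hydroxyphenoxy][(2R)-oxiran-2-yl]methyl}-1-bromo-5H-benzo[7]annulen-5-one | Brc1cc(OCc2ccccc2)c(OCc2ccccc2)c2c(=O)c(OCc3ccccc3)cc([C@@H](Oc3cc(O)cc(OCc4ccccc4)c3)[C@H]3CO3)cc12
F6 | step 18 | 3,4,6-tris(benzyloxy)-8-[(2R,3R)-7-(benzyloxy)-3,5-dihydroxy-3,4-dihydro-2H-1-benzopyran-2-yl]-1-bromo-5H-benzo[7]annulen-5-one | Brc1cc(OCc2ccccc2)c(OCc2ccccc2)c2c(=O)c(OCc3ccccc3)cc([C@H]3Oc4cc(OCc5ccccc5)cc(O)c4C[C@H]3O)cc12
F0 | step 26 | none | none
A1 | alternative 1 | deca-O-benzyl theaflavin-3-gallate with the free C3 hydroxyl on flavan F | O=C(O[C@@H]1Cc2c(OCc3ccccc3)cc(OCc3ccccc3)cc2O[C@@H]1c1cc(OCc2ccccc2)c(OCc2ccccc2)c2c(=O)c(OCc3ccccc3)cc([C@H]3Oc4cc(OCc5ccccc5)cc(OCc5ccccc5)c4C[C@H]3O)cc12)c1cc(OCc2ccccc2)c(OCc2ccccc2)c(OCc2ccccc2)c1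
A2 | alternative 1 | (2R,3R)-5,7-bis(benzyloxy)-2-[3,4,6-tris(benzyloxy)-8-{(R)-[3,5-bis(benzyloxy)phenoxy][(2R)-oxiran-2-yl]methyl}-5-oxo-5H-benzo[7]annulen-1-yl]-3,4-dihydro-2H-1-benzopyran-3-yl 3,4,5-tris(benzyloxy)benzoate | O=C(O[C@@H]1Cc2c(OCc3ccccc3)cc(OCc3ccccc3)cc2O[C@@H]1c1cc(OCc2ccccc2)c(OCc2ccccc2)c2c(=O)c(OCc3ccccc3)cc([C@@H](Oc3cc(OCc4ccccc4)cc(OCc4ccccc4)c3)[C@H]3CO3)cc12)c1cc(OCc2ccccc2)c(OCc2ccccc2)c(OCc2ccccc2)c1
A3 | alternative 2 | oxygen-bridged (6,9-epoxy) cycloadduct carrying galloylated flavan G and the flavan F keto side chain (one bridge diastereomer) | O=C(O[C@@H]1Cc2c(OCc3ccccc3)cc(OCc3ccccc3)cc2O[C@@H]1c1cc(OCc2ccccc2)c(OCc2ccccc2)c2c1[C@H]1O[C@H](C=C1C(=O)[C@H](OCc1ccc(OC)cc1)Cc1c(O[Si](C)(C)C(C)(C)C)cc(OCc3ccccc3)cc1OCc1ccccc1)C2=O)c1cc(OCc2ccccc2)c(OCc2ccccc2)c(OCc2ccccc2)c1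
A4 | alternative 2 | (2R,3R)-5,7-bis(benzyloxy)-2-[4,5-bis(benzyloxy)-3-(diazoacetyl)-2-formylphenyl]-3,4-dihydro-2H-1-benzopyran-3-yl 3,4,5-tris(benzyloxy)benzoate | O=C(O[C@@H]1Cc2c(OCc3ccccc3)cc(OCc3ccccc3)cc2O[C@@H]1c1cc(OCc2ccccc2)c(OCc2ccccc2)c(C(=O)C=[N+]=[N-])c1C=O)c1cc(OCc2ccccc2)c(OCc2ccccc2)c(OCc2ccccc2)c1
A5 | alternative 2 | (4R)-5-[2,4-bis(benzyloxy)-6-{[tert-butyl(dimethyl)silyl]oxy}phenyl]-4-[(4-methoxybenzyl)oxy]pent-1-yn-3-one | C#CC(=O)[C@H](OCc1ccc(OC)cc1)Cc1c(O[Si](C)(C)C(C)(C)C)cc(OCc2ccccc2)cc1OCc1ccccc1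
A6 | alternative 3 | 3,4-bis(benzyloxy)-1,8-dibromo-6-hydroxy-5H-benzo[7]annulen-5-one | O=c1c(O)cc(Br)cc2c(Br)cc(OCc3ccccc3)c(OCc3ccccc3)c12
A7 | alternative 3 | 4,5-bis(benzyloxy)-1,1,7-tribromo-2-hydroxy-1,1a,2,7b-tetrahydro-3H-cyclopropa[a]naphthalen-3-one | O=C1C(O)C2C(Br)(Br)C2c2c(Br)cc(OCc3ccccc3)c(OCc3ccccc3)c12
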